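**Retrosynthetic overview**

- Ring numbering: C1 (enol carbon), C2 (bears the acyl group), C3 (ketone), C4 (carbinol, S), C5, C6; C1' is the side-chain carbonyl. The last bond made is C1–C2, by Claisen-type transacylation of a 5-(3-oxoacyl)-γ-butyrolactone. Its lactone is both the C1 acyl donor and the mask of the C4 oxygen.
- The C3 ketone of that diketo lactone is carried as an alkyne carbon and is unmasked by conjugate hydration of an ynone lactone.
- Key disconnection C3–C4: terminal ynone HC≡C–CO–(CH2)12Ph plus methyl 4-oxobutanoate. The metalated ynone is a latent RCOCH2C(=O)(−) acyl anion, so a Michael-acceptor carbon is joined to an aldehyde carbon. The catalytic asymmetric addition sets C4, the only stereocentre, and brings all 25 carbons together.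
- The ynone comes from methyl 13-phenyltridecanoate and ethynylmagnesium bromide. The ester comes from 2-phenylethylmagnesium chloride and methyl 11-bromoundecanoate by copper-catalysed sp3–sp3 coupling.
- Ring order: the phenyl ring is bought, the temporary γ-lactone is closed right after the key step, and the cyclohexane-1,3-dione ring is closed last.

Assumption: (R)-BINOL is taken to send the alkynyl group to the Re face of the unbranched aldehyde (S product), by analogy with the Si-face sense of (S)-BINOL in alkynylzinc additions; both antipodes cost the same, and the target is written as one of its rapidly equilibrating enol tautomers.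

**Route**

Step 1
Reactants: 1 2-phenylethylmagnesium chloride; 2 methyl 11-bromoundecanoate
Product: 3 methyl 13-phenyltridecanoate
Conditions: Li2CuCl4 (3 mol %), NMP (4 equiv), THF, 0 °C to rt, slow addition of 1 (1.3 equiv); aq NH4Cl
Reagents that add atoms: none
Why: Kochi-type copper-catalysed sp3–sp3 cross-coupling of a primary alkyl Grignard reagent with a primary alkyl bromide, in which NMP makes the coupling outrun addition to the ester, and no stereocentre is involved.

Step 2
Reactants: 3 methyl 13-phenyltridecanoate; 4 ethynylmagnesium bromide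
Product: 6 15-phenylpentadec-1-yn-3-one, via Weinreb amide 5 (not isolated)
Conditions: MeNH(OMe)·HCl (1.5 equiv), iPrMgCl (3.0 equiv), THF, −15 °C, 1 h; then 4 (3 equiv), 0 °C to rt; inverse quench into cold 1 M HCl
Reagents that add atoms: N,O-dimethylhydroxylamine hydrochloride, CNOC.Cl (its N(OMe)Me group is in 5 only)
Why: One-pot Weinreb ketone synthesis, in which the chloromagnesium amide turns the ester into 5 and the chelated adduct of 5 with 4 holds at the ketone stage until the acid quench, which also keeps the freed amine protonated so that it cannot add to the ynone.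

Step 3
Reactants: 6 15-phenylpentadec-1-yn-3-one; 7 methyl 4-oxobutanoate
Product: 10 (5S)-5-(3-oxo-15-phenylpentadec-1-yn-1-yl)dihydrofuran-2(3H)-one, via ethylzinc acetylide 8 (not isolated), via hydroxy ynone ester 9 (not isolated)
Conditions: 6 (1.2 equiv), Et2Zn (1.2 equiv), HMPA (2 equiv), CH2Cl2, 0 °C to rt, 1 h; (R)-BINOL (20 mol %), Ti(OiPr)4 (50 mol %), then 7 (1.0 equiv), rt, 12 h; 1 M HCl; p-TsOH·H2O (5 mol %), toluene, 40 °C
Reagents that add atoms: diethylzinc, CC[Zn]CC (its EtZn group is in 8 only)
Why: Proposed new method: the sp C–H of 6 is its most acidic site and is zincated by Et2Zn/HMPA just as methyl propiolate is, the charge of 8 is delocalised into its ketone (cumulenolate), which switches off self-addition, and the (R)-BINOL–titanium complex then activates only the aldehyde and passes the alkynyl group to its Re face to set C4 as S, so that a Michael-acceptor carbon that will become the C3 carbonyl (a latent acyl anion) is bonded to an aldehyde carbon; the closest known reaction is the BINOL/Ti(OiPr)4/Et2Zn-catalysed asymmetric alkynylzinc addition of methyl propiolate to aliphatic aldehydes, and acid-catalysed γ-lactonisation of 9 follows.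

Step 4
Reactants: 10 (5S)-5-(3-oxo-15-phenylpentadec-1-yn-1-yl)dihydrofuran-2(3H)-one
Product: 13 oleiferinone [(6S)-3,6-dihydroxy-2-(13-phenyltridecanoyl)cyclohex-2-en-1-one], via diketo lactone 11 (not isolated), via ring-opened methyl ester 12 (not isolated)
Conditions: Ph3PAuCl (2 mol %), AgOTf (2 mol %), H2O (2 equiv), 1,4-dioxane, rt; evaporate, toluene azeotrope; NaOMe (3 equiv), MeOH, 0 to 40 °C; cold 1 M HCl
Reagents that add atoms: water, O; sodium methoxide, C[O-].[Na+] (its methoxy group is in 12 only)
Why: Cationic gold promotes the β-selective (Michael-type) hydration known for alkynones and so puts the new carbonyl at C3, while the lactone keeps the C4 oxygen from closing a 3(2H)-furanone and cannot itself take part because its carbonyl oxygen points away from the alkyne; methoxide then deprotonates C2, opens the lactone reversibly to 12, and the diketonate carbon is acylated by the ester (Dieckmann-type Claisen condensation, 6-exo-trig) with the very acidic triketone enolate as thermodynamic sink, and C4 is not touched because its neighbouring ketone is part of an enolate anion throughout.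

**Compound list**

1 | 2-phenylethylmagnesium chloride | Cl[Mg]CCc1ccccc1 | starting material
2 | methyl 11-bromoundecanoate | COC(=O)CCCCCCCCCCBr | starting material
3 | methyl 13-phenyltridecanoate | COC(=O)CCCCCCCCCCCCc1ccccc1 | intermediate
4 | ethynylmagnesium bromide | C#C[Mg]Br | starting material
5 | N-methoxy-N-methyl-13-phenyltridecanamide | CON(C)C(=O)CCCCCCCCCCCCc1ccccc1 | intermediate
6 | 15-phenylpentadec-1-yn-3-one | C#CC(=O)CCCCCCCCCCCCc1ccccc1 | intermediate
7 | methyl 4-oxobutanoate | COC(=O)CCC=O | starting material
8 | ethyl(3-oxo-15-phenylpentadec-1-yn-1-yl)zinc | CC[Zn]C#CC(=O)CCCCCCCCCCCCc1ccccc1 | intermediate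
9 | methyl (4S)-4-hydroxy-7-oxo-19-phenylnonadec-5-ynoate | COC(=O)CC[C@H](O)C#CC(=O)CCCCCCCCCCCCc1ccccc1 | intermediate
10 | (5S)-5-(3-oxo-15-phenylpentadec-1-yn-1-yl)dihydrofuran-2(3H)-one | O=C1CC[C@@H](C#CC(=O)CCCCCCCCCCCCc2ccccc2)O1 | intermediate
11 | (5S)-5-(3-oxo-15-phenylpentadecanoyl)dihydrofuran-2(3H)-one | O=C1CC[C@@H](C(=O)CC(=O)CCCCCCCCCCCCc2ccccc2)O1 | intermediate
12 | methyl (4S)-4-hydroxy-5,7-dioxo-19-phenylnonadecanoate | COC(=O)CC[C@H](O)C(=O)CC(=O)CCCCCCCCCCCCc1ccccc1 | intermediate
13 | oleiferinone, (6S)-3,6-dihydroxy-2-(13-phenyltridecanoyl)cyclohex-2-en-1-one | O=C(CCCCCCCCCCCCc1ccccc1)C1=C(O)CC[C@H](O)C1=O | target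

**Step count**

Total step count: 4. Longest linear sequence: 4 steps (1 and 2 to 3, then 6, then 10, then 13).

**Steps most likely to fail**

Step 3 is the most exposed.
- The zincated ynone may be too weak a nucleophile.
- 6 may enolise at its CH2 and give aldol products.
- The ketone of 9 may be attacked once the aldehyde is used up.
- The ee on this unbranched aldehyde is unproven.

The fallback sets out from 7 and 3 and comes back at 10. It carries C3 as a plain silylacetylide and brings in the acyl group afterwards. Trimethylsilylacetylene is added to 7 with Et2Zn, (R)-BINOL and Ti(OiPr)4 to give methyl (4S)-4-hydroxy-6-(trimethylsilyl)hex-5-ynoate F1. This is lactonised with catalytic p-TsOH to (5S)-5-[(trimethylsilyl)ethynyl]dihydrofuran-2(3H)-one F2 and desilylated with TBAF/AcOH to (5S)-5-ethynyldihydrofuran-2(3H)-one F3. In parallel, 3 is saponified with LiOH to 13-phenyltridecanoic acid F4 and converted with SOCl2 into 13-phenyltridecanoyl chloride F5. Acylative Sonogashira coupling of F3 with F5 (PdCl2(PPh3)2, CuI, Et3N, THF, rt) gives 10.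

Step 4 is second.
- The free C4 alkoxide of 12 may close onto C1' and end as a 3(2H)-furanone.
- The stabilised diketonate may acylate too slowly.
- Residual water may saponify the ester.

The fallback sets out from 9 and comes back at 13. It replaces the lactone isomerisation with a Dieckmann closure of an acyclic, silyl-protected ester under a non-nucleophilic base. 9 is isolated by leaving out the acid treatment and silylated (TBSCl, imidazole, DMF) to methyl (4S)-4-[(tert-butyldimethylsilyl)oxy]-7-oxo-19-phenylnonadec-5-ynoate F6. Hydration (Ph3PAuCl, AgOTf, H2O, dioxane) gives methyl (4S)-4-[(tert-butyldimethylsilyl)oxy]-5,7-dioxo-19-phenylnonadecanoate F7. KOtBu in THF at 0 °C closes the ring to (6S)-6-[(tert-butyldimethylsilyl)oxy]-3-hydroxy-2-(13-phenyltridecanoyl)cyclohex-2-en-1-one F8. HF·pyridine in THF then frees 13.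

Step 2 is third.
- In the one-pot version, surplus N,O-dimethylhydroxylamine can add to the terminal ynone at the quench.
- Amide formation may stay incomplete.

The fallback sets out from 3 and comes back at 6. It goes through the aldehyde oxidation level instead of acyl substitution. DIBAL-H (toluene, −78 °C) gives 13-phenyltridecanal F9. Addition of 4 gives racemic 15-phenylpentadec-1-yn-3-ol F10. Oxidation with MnO2 (or Dess–Martin periodinane) gives 6.

**Further compounds**

F1 | step 3 | methyl (4S)-4-hydroxy-6-(trimethylsilyl)hex-5-ynoate | COC(=O)CC[C@H](O)C#C[Si](C)(C)C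
F2 | step 3 | (5S)-5-[(trimethylsilyl)ethynyl]dihydrofuran-2(3H)-one | O=C1CC[C@@H](C#C[Si](C)(C)C)O1
F3 | step 3 | (5S)-5-ethynyldihydrofuran-2(3H)-one | O=C1CC[C@@H](C#C)O1
F4 | step 3 | 13-phenyltridecanoic acid | OC(=O)CCCCCCCCCCCCc1ccccc1
F5 | step 3 | 13-phenyltridecanoyl chloride | ClC(=O)CCCCCCCCCCCCc1ccccc1
F6 | step 4 | methyl (4S)-4-[(tert-butyldimethylsilyl)oxy]-7-oxo-19-phenylnonadec-5-ynoate | COC(=O)CC[C@H](O[Si](C)(C)C(C)(C)C)C#CC(=O)CCCCCCCCCCCCc1ccccc1
F7 | step 4 | methyl (4S)-4-[(tert-butyldimethylsilyl)oxy]-5,7-dioxo-19-phenylnonadecanoate | COC(=O)CC[C@H](O[Si](C)(C)C(C)(C)C)C(=O)CC(=O)CCCCCCCCCCCCc1ccccc1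
F8 | step 4 | (6S)-6-[(tert-butyldimethylsilyl)oxy]-3-hydroxy-2-(13-phenyltridecanoyl)cyclohex-2-en-1-one | O=C(CCCCCCCCCCCCc1ccccc1)C1=C(O)CC[C@H](O[Si](C)(C)C(C)(C)C)C1=O
F9 | step 2 | 13-phenyltridecanal | O=CCCCCCCCCCCCCc1ccccc1
F10 | step 2 | 15-phenylpentadec-1-yn-3-ol (racemic) | C#CC(O)CCCCCCCCCCCCc1ccccc1
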